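**Retrosynthetic overview**

1. Target ⇐ E1cB unmasking of the α‑methylene lactone (from a 13‑acetoxymethyl lactone), angeloylation of an 8β‑alcohol, reduction of a C8 ketone.
2. Ten‑membered ring ⇐ two‑carbon ring expansion of a lactone‑fused cyclooct‑4‑enone: silyl enol ether + dichloroketene → 1‑siloxybicyclo[6.2.0]decanone → spiro‑oxirane → fluoride‑triggered epoxy‑alkoxide fragmentation. This inserts C9 and C10, delivers C14–O and the ring‑cis C1=C10 olefin.
3. Eight‑membered ring ⇐ ring‑closing metathesis (C4=C5) on a trans‑β,γ‑disubstituted γ‑lactone.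
4. γ‑Lactone ⇐ dithiane‑anion 1,4‑addition / formaldehyde trapping on (R)‑5‑vinylbutenolide (from acrolein + methyl propiolate); dithiane arm ⇐ (S)‑epichlorohydrin + isopropenylmagnesium bromide + 1,3‑dithiane.
5. Ring order: γ‑lactone → cyclooctene → (transient cyclobutane and oxirane) → cyclodecadiene.

Assumption: atom labels C1–C15 are the germacrane numbers of the target (C12 lactone C=O, C13 exocyclic CH2, C14 acetoxymethyl carbon, C15 methyl), α/β mean below/above the ring with H‑7 α; the target is read as 2S,6R,7R,8R, both ring olefins cis within the ring, ester = angelate; in step 3 the ProPhenol antipode that gives the (R)‑carbinol is meant.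

**Step 1**
Reactants: 1 (S)-epichlorohydrin; 2 isopropenylmagnesium bromide
Product: 4 (S)-2-(2-methylprop-2-en-1-yl)oxirane, via bromomagnesium chlorohydrin alkoxide 3 (not isolated)
Conditions: CuI (5 mol%), THF, −40 → 0 °C; then aq. NaOH, 0 °C → rt
Reagents that add atoms: none
Why: Cu‑catalysed Grignard opening at the epoxide CH2 followed by base closure of the chlorohydrin (epichlorohydrin homologation); the carbinol carbon (future C2) is never touched, so its configuration comes from the chiral pool.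

**Step 2**
Reactants: 5 1,3-dithiane; 4 (S)-2-(2-methylprop-2-en-1-yl)oxirane
Product: 7 (S)-tert-butyl{[1-(1,3-dithian-2-yl)-4-methylpent-4-en-2-yl]oxy}dimethylsilane, via lithium alkoxide 6 (not isolated)
Conditions: n-BuLi, THF, −30 °C; 4, −30 → 0 °C; then TBSOTf, −78 → 0 °C
Reagents that add atoms: tert-butyldimethylsilyl triflate, CC(C)(C)[Si](C)(C)OS(=O)(=O)C(F)(F)F
Why: Corey–Seebach dithiane anion opens the terminal epoxide at C1 (SN2, stereocentre untouched) and the lithium alkoxide is silylated in the same flask.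

**Step 3**
Reactants: 8 acrolein; 9 methyl propiolate
Product: 10 methyl (R)-4-hydroxyhex-5-en-2-ynoate
Conditions: ProPhenol (10 mol%), Me2Zn, Ph3PO (20 mol%), toluene, 0 °C; aq. NH4Cl
Reagents that add atoms: none
Why: Zn–ProPhenol catalysed enantioselective alkynylation of an enal with a propiolate; the catalyst sets C6 (R).

**Step 4**
Reactants: 10 methyl (R)-4-hydroxyhex-5-en-2-ynoate
Product: 12 (R)-5-vinylfuran-2(5H)-one, via (Z)-hydroxy dienoate 11 (not isolated)
Conditions: H2 (1 atm, 1 equiv), Lindlar Pd, quinoline, EtOAc, rt; then PPTS (cat.), CH2Cl2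
Reagents that add atoms: none
Why: Lindlar semi‑hydrogenation gives the (Z)-γ‑hydroxy enoate, which lactonises to the butenolide without touching C6 or the terminal vinyl group.

**Step 5**
Reactants: 7 dithiane silyl ether; 12 (R)-5-vinylfuran-2(5H)-one
Product: 14 (5R)-3-(hydroxymethyl)-4-{2-[(2S)-2-(TBSO)-4-methylpent-4-en-1-yl]-1,3-dithian-2-yl}-5-vinyldihydrofuran-2(3H)-one (3,4-trans; 4,5-trans), via lithium lactone enolate 13 (not isolated)
Conditions: 7, t-BuLi, THF/HMPA (10:1), −78 °C; 12, −78 °C; CH2O (g), −78 → −45 °C; AcOH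
Reagents that add atoms: formaldehyde, C=O
Why: conjugate addition of the 2‑lithio‑1,3‑dithiane (acyl anion equivalent, HMPA favours 1,4) anti to the C6 vinyl group sets C7 (trans lactone), and the enolate is trapped by formaldehyde anti to the new C7 substituent (aldol), which installs C13 as CH2OH.

**Step 6**
Reactants: 14 all‑trans lactone
Product: 15 cyclooctene‑fused lactone (ring C1–C8; cis C4=C5 bearing 4‑Me; 2α‑OTBS; C8 = spiro 1,3‑dithiane carbon; trans γ‑lactone with O on C6 α and C11 on C7 β; 11‑CH2OH α)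
Conditions: Grubbs II (10 mol%), CH2Cl2 (1 mM), 40 °C
Reagents that add atoms: none
Why: ring‑closing metathesis of the vinyl and isopropenyl groups, helped by the trans‑disposed chains on the lactone and the gem‑disubstituted dithiane carbon; the eight‑membered ring forces the trisubstituted C4=C5 olefin to be ring‑cis.

**Step 7**
Reactants: 15 cyclooctene‑fused lactone
Product: 16 8‑oxo analogue of 15 (C8 dithiane replaced by C=O)
Conditions: PhI(O2CCF3)2, MeCN/H2O (9:1), 0 °C
Reagents that add atoms: water, O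
Why: oxidative dethioacetalisation with hypervalent iodine unmasks the C8 ketone under non‑basic conditions, so the β‑acyloxy ketone, silyl ether, free alcohol and olefin survive.

**Step 8**
Reactants: 16 cyclooctenone lactone
Product: 17 bis‑TMS derivative (ring‑cis C1=C8 trimethylsilyl enol ether; 13‑O‑TMS)
Conditions: LDA (2.3 equiv), TMSCl (6 equiv), THF, −78 °C (internal quench); Et3N, pentane work‑up
Reagents that add atoms: chlorotrimethylsilane, C[Si](C)(C)Cl
Why: kinetic deprotonation at the less hindered C1 methylene (not the tertiary C7–H) with in situ silylation gives the C1=C8 silyl enol ether and also caps the primary alcohol.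

**Step 9**
Reactants: 17 silyl enol ether
Product: 18 cis‑fused dichlorocyclobutanone (four‑membered ring C8–C9Cl2–C10(=O)–C1 on the β face; 8α‑OTMS; H‑1 α)
Conditions: Cl2CHCOCl, Et3N, hexanes, 0 °C → rt
Reagents that add atoms: dichloroacetyl chloride, O=C(Cl)C(Cl)Cl
Why: ketene–enol ether [2+2] cycloaddition, with the ketene carbonyl carbon bonding to nucleophilic C1 and CCl2 to C8, suprafacial so the ring is cis‑fused; approach anti to the C2 silyloxy group is assumed, and both new centres are erased in step 12.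

**Step 10**
Reactants: 18 dichlorocyclobutanone
Product: 19 cyclobutanone (C9H2; 13‑OH free; bridgehead 8α‑OTMS kept)
Conditions: Zn dust, AcOH, i‑PrOH/H2O, 0 °C → rt
Reagents that add atoms: none
Why: zinc reductive dechlorination of the α,α‑dichlorocyclobutanone; the aqueous acid hydrolyses the primary TMS ether while the hindered bridgehead TMS ether survives.

**Step 11**
Reactants: 19 cyclobutanone
Product: 20 spiro‑oxirane (C10 spiro epoxide O–C14H2; oxirane O endo, cis to C2 and C7; C14 exo)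
Conditions: Me3S+ I−, n‑BuLi, THF, −10 °C; then 19, −78 → 0 °C
Reagents that add atoms: trimethylsulfonium iodide, C[S+](C)C.[I-]
Why: Corey–Chaykovsky epoxidation; the ylide attacks the strained cyclobutanone (not the lactone) from the convex exo face, so the oxirane oxygen ends endo, syn to C2.

**Step 12**
Reactants: 20 spiro‑oxirane
Product: 23 2α-TBSO-13,14-diacetoxy-8-oxo-11βH-cis,cis-germacra-1(10),4-dien-6α,12-olide, via bridgehead alkoxide 21 (not isolated), via ring‑expanded C14 alkoxide 22 (not isolated)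
Conditions: TBAF (1.1 equiv), THF, −40 → 0 °C; then Ac2O, pyridine, DMAP (cat.), 0 °C
Reagents that add atoms: acetic anhydride, CC(=O)OC(C)=O
Why: Proposed new method: fluoride removes the bridgehead TMS group and the tertiary C8 alkoxide pushes into the C1–C8 ring‑fusion bond while the endo C10–O oxirane bond leaves (Grob‑type epoxy‑alkoxide fragmentation driven by loss of cyclobutane and oxirane strain), giving C8=O, the C1=C10 olefin and the C14 alkoxide, i.e. a two‑carbon ring expansion of the cyclooctane to the cyclodecadiene; because the oxirane oxygen is syn to C2, the least‑motion anti fragmentation places C2 and C9 cis (ring‑cis olefin), and cleavage of the fusion bond rather than C8–C9 is expected because it gives the trisubstituted endocyclic olefin and releases the bicycle; the closest known reactions are Holton‑type epoxy‑alcohol fragmentations and the retro‑aldol opening of 1‑siloxybicyclo[n.2.0]alkanones to ring‑expanded 1,3‑diones; both primary oxygens (C13, C14) are then acetylated in the same flask.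

**Step 13**
Reactants: 23 8‑oxo diacetate
Product: 24 2α-TBSO-13,14-diacetoxy-8β-hydroxy-11βH-cis,cis-germacra-1(10),4-dien-6α,12-olide
Conditions: NaBH4, CeCl3·7H2O, MeOH, −78 °C
Reagents that add atoms: none
Why: Luche‑type ketone reduction in which hydride is expected to attack the α face, anti to the β‑oriented C7–C11 bond, giving the 8β‑alcohol; acetates and lactone are inert at −78 °C.

**Step 14**
Reactants: 24 8β‑alcohol; 25 angelic acid
Product: 26 2α-TBSO-13,14-diacetoxy-8β-angeloyloxy-11βH-cis,cis-germacra-1(10),4-dien-6α,12-olide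
Conditions: 25, 2,4,6-Cl3C6H2COCl, Et3N, toluene, rt; then 24, 60 °C
Reagents that add atoms: none
Why: Yamaguchi mixed‑anhydride esterification without DMAP acylates the secondary alcohol while avoiding angelate‑to‑tiglate isomerisation.

**Step 15**
Reactants: 26 angelate
Product: 27 2‑O‑TBS ether of the target (α‑methylene lactone formed)
Conditions: DBU, CH2Cl2, 0 °C
Reagents that add atoms: none
Why: E1cB elimination of the β‑acetoxy group of the α‑(acetoxymethyl) lactone; only this acetate sits β to an acidic α‑proton, so the allylic C14 acetate and the angelate stay.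

**Step 16**
Reactants: 27 TBS ether
Product: 28 target, 14-acetoxy-8β-angeloyloxy-2α-hydroxy-cis,cis-germacra-1(10),4,11(13)-trien-6α,12-olide
Conditions: HF·pyridine, pyridine/THF, 0 °C → rt
Reagents that add atoms: none
Why: buffered fluoride desilylation of the secondary TBS ether leaves the esters and the α‑methylene lactone untouched.

**Compound list**

1 | (S)-epichlorohydrin | ClC[C@@H]1CO1 | starting material
2 | isopropenylmagnesium bromide | C=C(C)[Mg]Br | starting material
3 | bromomagnesium alkoxide of (S)-1-chloro-4-methylpent-4-en-2-ol | C=C(C)C[C@H](O[Mg]Br)CCl | intermediate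
4 | (S)-2-(2-methylprop-2-en-1-yl)oxirane | C=C(C)C[C@@H]1OC1 | intermediate
5 | 1,3-dithiane | C1CSCSC1 | starting material
6 | lithium alkoxide of (S)-1-(1,3-dithian-2-yl)-4-methylpent-4-en-2-ol | C=C(C)C[C@H](O[Li])CC1SCCCS1 | intermediate
7 | (S)-tert-butyl{[1-(1,3-dithian-2-yl)-4-methylpent-4-en-2-yl]oxy}dimethylsilane | C=C(C)C[C@H](O[Si](C)(C)C(C)(C)C)CC1SCCCS1 | intermediate
8 | acrolein | C=CC=O | starting material
9 | methyl propiolate | C#CC(=O)OC | starting material
10 | methyl (R)-4-hydroxyhex-5-en-2-ynoate | C=C[C@@H](O)C#CC(=O)OC | intermediate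
11 | methyl (R,Z)-4-hydroxyhexa-2,5-dienoate | C=C[C@@H](O)/C=C\C(=O)OC | intermediate
12 | (R)-5-vinylfuran-2(5H)-one | O=C1C=C[C@@H](C=C)O1 | intermediate
13 | lithium enolate of the 1,4‑adduct (lactone C11 enolate; C6 vinyl and C7 dithianyl trans) | [Li]OC1=C[C@H](C2(C[C@@H](O[Si](C)(C)C(C)(C)C)CC(C)=C)SCCCS2)[C@@H](C=C)O1 | intermediate
14 | (5R)-3-(hydroxymethyl)-4-{2-[(2S)-2-(TBSO)-4-methylpent-4-en-1-yl]-1,3-dithian-2-yl}-5-vinyldihydrofuran-2(3H)-one, 3,4-trans, 4,5-trans | O=C1O[C@H](C=C)[C@@H](C2(C[C@@H](O[Si](C)(C)C(C)(C)C)CC(C)=C)SCCCS2)[C@@H]1CO | intermediate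
15 | cyclooctene‑fused lactone: ring C1–C8, cis C4=C5 (4‑Me), 2α‑OTBS, C8 spiro‑1,3‑dithiane, trans γ‑lactone (O–C6 α, C7–C11 β), 11‑CH2OH α | O=C1O[C@@H]2/C=C(/C)C[C@H](O[Si](C)(C)C(C)(C)C)CC3(SCCCS3)[C@H]2[C@@H]1CO | intermediate
16 | 8‑oxo analogue of 15 | O=C1O[C@@H]2/C=C(/C)C[C@H](O[Si](C)(C)C(C)(C)C)CC(=O)[C@H]2[C@@H]1CO | intermediate
17 | ring‑cis C1=C8 trimethylsilyl enol ether of 16, 13‑O‑TMS | O=C1O[C@@H]2/C=C(/C)C[C@H](O[Si](C)(C)C(C)(C)C)/C=C(/O[Si](C)(C)C)[C@H]2[C@@H]1CO[Si](C)(C)C | intermediate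
18 | cis‑fused 9,9‑dichlorocyclobutanone (C8–C9–C10(=O)–C1 on β face, 8α‑OTMS, H‑1 α), 13‑O‑TMS | O=C1O[C@@H]2/C=C(/C)C[C@H](O[Si](C)(C)C(C)(C)C)[C@H]3C(=O)C(Cl)(Cl)[C@@]3(O[Si](C)(C)C)[C@H]2[C@@H]1CO[Si](C)(C)C | intermediate
19 | dechlorinated cyclobutanone, 13‑OH free, 8α‑OTMS | O=C1O[C@@H]2/C=C(/C)C[C@H](O[Si](C)(C)C(C)(C)C)[C@H]3C(=O)C[C@@]3(O[Si](C)(C)C)[C@H]2[C@@H]1CO | intermediate
20 | C10 spiro‑oxirane of 19 (oxirane O endo, cis to C2/C7; C14 exo) | O=C1O[C@@H]2/C=C(/C)C[C@H](O[Si](C)(C)C(C)(C)C)[C@H]3[C@]4(CO4)C[C@@]3(O[Si](C)(C)C)[C@H]2[C@@H]1CO | intermediate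
21 | bridgehead C8 alkoxide of desilylated 20, tetrabutylammonium salt | O=C1O[C@@H]2/C=C(/C)C[C@H](O[Si](C)(C)C(C)(C)C)[C@H]3[C@]4(CO4)C[C@@]3([O-])[C@H]2[C@@H]1CO.CCCC[N+](CCCC)(CCCC)CCCC | intermediate
22 | ring‑expanded ten‑membered 8‑ketone with ring‑cis C1=C10 and C14 alkoxide, tetrabutylammonium salt | OC[C@@H]1C(=O)O[C@@H]2/C=C(/C)C[C@H](O[Si](C)(C)C(C)(C)C)/C=C(/C[O-])CC(=O)[C@@H]12.CCCC[N+](CCCC)(CCCC)CCCC | intermediate
23 | 2α-TBSO-13,14-diacetoxy-8-oxo-11βH-cis,cis-germacra-1(10),4-dien-6α,12-olide | CC(=O)OC[C@@H]1C(=O)O[C@@H]2/C=C(/C)C[C@H](O[Si](C)(C)C(C)(C)C)/C=C(/COC(C)=O)CC(=O)[C@@H]12 | intermediate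
24 | 8β‑hydroxy analogue of 23 | CC(=O)OC[C@@H]1C(=O)O[C@@H]2/C=C(/C)C[C@H](O[Si](C)(C)C(C)(C)C)/C=C(/COC(C)=O)C[C@@H](O)[C@@H]12 | intermediate
25 | angelic acid, (Z)-2-methylbut-2-enoic acid | C/C=C(/C)C(=O)O | starting material
26 | 8β‑angelate of 24 | CC(=O)OC[C@@H]1C(=O)O[C@@H]2/C=C(/C)C[C@H](O[Si](C)(C)C(C)(C)C)/C=C(/COC(C)=O)C[C@@H](OC(=O)/C(C)=C\C)[C@@H]12 | intermediate
27 | 2‑O‑TBS ether of the target | C=C1C(=O)O[C@@H]2/C=C(/C)C[C@H](O[Si](C)(C)C(C)(C)C)/C=C(/COC(C)=O)C[C@@H](OC(=O)/C(C)=C\C)[C@@H]12 | intermediate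
28 | 14-acetoxy-8β-angeloyloxy-2α-hydroxy-cis,cis-germacra-1(10),4,11(13)-trien-6α,12-olide | C=C1C(=O)O[C@@H]2/C=C(/C)C[C@H](O)/C=C(/COC(C)=O)C[C@@H](OC(=O)/C(C)=C\C)[C@@H]12 | target

**Step count and risk**

Total steps: 16. Longest linear sequence: 14 (steps 1, 2, 5–16; the branch 3, 4, 5–16 is equally long).

Most likely to fail:

Step 12 (proposed new fragmentation). Risks are cleavage of C8–C9 instead of the fusion bond, or an exo oxirane giving the ring‑trans olefin. The fallback uses known alkoxy‑radical chemistry, sets out from 19 and returns at 23. Wittig methylenation of 19 (Ph3P=CH2, THF, 0 °C) gives the methylenecyclobutane F3. Acetylation of the primary alcohol (Ac2O, pyridine) gives the 13‑acetate F4. Mild acidic methanolysis (PPTS, MeOH, 0 °C) removes the bridgehead TMS group to give the tertiary cyclobutanol F5. Under Suárez conditions (PhI(OAc)2, I2, hν, cyclohexane/CH2Cl2) the C8 alkoxy radical undergoes β‑scission of the C1–C8 fusion bond to the secondary allylic radical, which is trapped by iodine at C14 to give the ring‑expanded 14‑iodo 8‑ketone F6. Displacement with KOAc (DMF, rt) gives 23. Olefin geometry is less well controlled here, although the ring favours the cis isomer.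

Step 13 (facial selectivity of the C8 reduction in a flexible ten‑membered ring). The fallback sets out from 23 and returns at 26. If hydride delivery gives mainly the 8α-hydroxy epimer F7, it is esterified with inversion by a Mitsunobu reaction with angelic acid 25 (PPh3, DIAD, toluene, 0 °C → rt), which gives 26 directly.

Step 3 (acrolein is a polymerisation‑prone substrate for catalytic asymmetric alkynylation). The fallback sets out from 8 and 9 and returns at 10. Lithiated 9 (LiHMDS, THF, −78 °C) is added to 8 to give racemic methyl 4-hydroxyhex-5-en-2-ynoate F1, which is resolved by lipase‑catalysed acylation (Amano PS, vinyl acetate, MTBE, about 50 % conversion). Taking the (R)-enantiomer as the fast‑reacting one, methyl (R)-4-acetoxyhex-5-en-2-ynoate F2 is separated and cleaved by acidic methanolysis (AcCl/MeOH, 0 °C) to 10. If the enzyme prefers the other antipode, the unreacted alcohol is 10 itself.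

**Further compounds**

F1 | step 3 | racemic methyl 4-hydroxyhex-5-en-2-ynoate | C=CC(O)C#CC(=O)OC
F2 | step 3 | methyl (R)-4-acetoxyhex-5-en-2-ynoate | C=C[C@@H](OC(C)=O)C#CC(=O)OC
F3 | step 12 | C10 methylenecyclobutane from 19 (8α‑OTMS, 13‑OH) | O=C1O[C@@H]2/C=C(/C)C[C@H](O[Si](C)(C)C(C)(C)C)[C@H]3C(=C)C[C@@]3(O[Si](C)(C)C)[C@H]2[C@@H]1CO
F4 | step 12 | 13‑acetate of F3 | O=C1O[C@@H]2/C=C(/C)C[C@H](O[Si](C)(C)C(C)(C)C)[C@H]3C(=C)C[C@@]3(O[Si](C)(C)C)[C@H]2[C@@H]1COC(C)=O
F5 | step 12 | bridgehead tertiary cyclobutanol from F4 | O=C1O[C@@H]2/C=C(/C)C[C@H](O[Si](C)(C)C(C)(C)C)[C@H]3C(=C)C[C@@]3(O)[C@H]2[C@@H]1COC(C)=O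
F6 | step 12 | 2α-TBSO-13-acetoxy-14-iodo-8-oxo-11βH-cis,cis-germacra-1(10),4-dien-6α,12-olide | CC(=O)OC[C@@H]1C(=O)O[C@@H]2/C=C(/C)C[C@H](O[Si](C)(C)C(C)(C)C)/C=C(/CI)CC(=O)[C@@H]12
F7 | step 13 | 8α‑hydroxy epimer of 24 | CC(=O)OC[C@@H]1C(=O)O[C@@H]2/C=C(/C)C[C@H](O[Si](C)(C)C(C)(C)C)/C=C(/COC(C)=O)C[C@H](O)[C@@H]12
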